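The readings were computed on assumed constants; the scatter is artificial.

A bimolecular step slows as its reactants thin out, so I asked which reactant gives out first in the east flask, and the charge points to the coupling partner, the limiting reagent, at 0.136 M against 0.17 M of starting material.

- east: starting material 0.17 M; coupling partner 0.136 M; protic impurity 0.17 M; the very flask that is asked about, followed so far
- flask: starting material 0.17 M; coupling partner 0.136 M; protic impurity 0.170 M; time 20 h

- east (time / h: target / %): 0.417: 21.5; 0.667: 27.0; 1.33: 29.3; 2.50: 28.4; 4.00: 23.8

(readings scatter by 1 percentage point)

- percentages count the starting material that a species holds: one idle adduct counts as two
- target is meant together with its idle adduct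
- what may be going on: starting material + coupling partner <-> isomer of the product; coupling partner + protic impurity -> quenched reagent; starting material + coupling partner <-> target; coupling partner -> decomposed reagent; starting material + target <-> idle adduct
- in an amount of target, one idle adduct counts as one target

1. when, up to 20 h, the flask holds most target
2. the amount of target, in percent of the starting material charged, at that time
3. the first time at which target reaches 21%, in the same percent

The flask asked about is the east run itself, so these readings are its own early curve and need no scaling. I built it up one process at a time, in fractions of the charge, with b the fraction of partner left.

First I took the main step, starting material + coupling partner to target, with nothing else running. Each unit of target then takes 1.25 units of b; this partner draw, charged starting material over charged partner, treats an idle adduct as one target, since it holds one partner. This step stops where b reaches zero, at 80.0% target, yet the highest reading, 29.3%, accounts for 36.6% of the partner.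

Next I made the step reversible, which gives a plateau instead of that ceiling but no fall. Last I added the partner's losses to the isomer of the product, protic impurity and decomposition, which lower b without making target. A reversible target can then follow b down, as the readings do from 28.4% at 2.50 h to 23.8% at 4.00 h.

So I committed to one early maximum, about 29.3% near 1.33 h, and to a crossing of 21% at 0.407 h, by proportion from the first reading.

The forecast, later and higher at the peak than my reading, gave 29.5% at 1.5 h and the crossing at 0.4 h, adding “No later recovery is expected”.

The flask gives 29.9% at 1.61 h and reaches 21% at 0.449 h.

    starting material + coupling partner ⇌ isomer of the product (K = 34.0 M⁻¹, k = 0.604 M⁻¹ h⁻¹)
    coupling partner + protic impurity → quenched reagent (k = 1.78 M⁻¹ h⁻¹)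
    starting material + coupling partner ⇌ target (K = 12.4 M⁻¹, k = 6.18 M⁻¹ h⁻¹)
    coupling partner → decomposed reagent (k = 0.247 h⁻¹)
    starting material + target ⇌ idle adduct, settled at all times (K = 5.80 M⁻¹)

At that peak the draw puts 37.4% of this flask's partner in target and 4.99% in the isomer of the product, while 20.7% stands free, 19.6% is quenched and 17.4% is decomposed. The neighbour flask, charged with 0.068 M of starting material, has a draw of 0.500. Its best target, 35.2%, is higher than this flask's, yet takes less partner, 17.6% of the charge. At its end, 0.63% of its partner is left unbound.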